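Labdane numbering (C1–C20) is used throughout.

**Plan**
- Cuts, in retrosynthetic order: the C19 acetate; the butenolide (C13=C14 and its lactone C–O); C8=C17; C9–C11; C6=C7 (ring B); C4–C5 (ring A); C10–CH3 and C10–C9; C1–C2.
- Enabling feature: in ring A (C1, C2, C3, C4, C5, C10), C4–C5 links a quaternary carbon to the methine that carries C6. With C6 written as CO2H and a C2=C3 alkene added, C6–C5–C4–C3=C2 is a γ,δ-unsaturated acid. The remaining ring atoms C10–C1 tie its ester half and allyl half together as a δ-lactone.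
- Forward order: C1–C2 (vinylogous aldol), then the δ-lactone, then the two carbon groups on C10, then ring A by [3,3] shift. Ring B follows by Wacker oxidation and aldol condensation, then the C9 side chain, the C8 methylene, the butenolide and the acetate.
- Stereochemistry: C2 comes from a catalytic asymmetric aldol addition and C10 is relayed from C2 by anti cuprate addition. C4 and C5 come from C2 and the (E)-alkene through a boat [3,3] shift, and C9 is set by equilibration to the equatorial side chain.

Key step: step 10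

Assumption: (S)-Tol-BINAP is taken to be the ligand antipode that gives the (R)-carbinol 10; if the sense of induction is the opposite, the (R)-ligand is used and nothing else changes.

Step 1
Reactants: 1 prop-2-yn-1-ol
Product: 3 (E)-3-iodo-2-methylprop-2-en-1-ol, via alkenylalane 2 (not isolated)
Conditions: AlMe3 (3 equiv), Cp2ZrCl2 (0.25 equiv), CH2Cl2, 0 °C → rt; I2, THF, −30 °C; aq. K2CO3
Reagents that add atoms: trimethylaluminium C[Al](C)C; iodine II
Why: Zirconium-catalysed Negishi carboalumination adds CH3 and Al syn across the alkyne with Al at the terminus, and iodinolysis with retention should fix the (E)-geometry that later encodes C4.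

Step 2
Reactants: 3 (E)-3-iodo-2-methylprop-2-en-1-ol
Product: 4 {[(E)-3-iodo-2-methylprop-2-enyl]oxymethyl}benzene
Conditions: NaH, BnBr, Bu4NI (cat.), THF, 0 °C → rt
Reagents that add atoms: benzyl bromide BrCc1ccccc1
Why: Williamson etherification of the primary alkoxide installs a benzyl ether that tolerates every base, hydride and oxidant up to step 17 and is removed in the hydrogenation of step 18.

Step 3
Reactants: 4 (E)-iodoalkenyl benzyl ether
Product: 6 (E)-4-(benzyloxy)-3-methylbut-2-enal, via alkenyllithium 5 (not isolated)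
Conditions: t-BuLi (2 equiv), Et2O, −78 °C; DMF, −78 → 0 °C; aq. NH4Cl
Reagents that add atoms: N,N-dimethylformamide CN(C)C=O; tert-butyllithium [Li]C(C)(C)C (lithium of 5 only)
Why: Iodine–lithium exchange keeps the alkene geometry, and formylation of an alkenyllithium with DMF is a standard route to (E)-enals.

Step 4
Reactants: 7 2,2,6-trimethyl-4H-1,3-dioxin-4-one
Product: 8 [(2,2-dimethyl-6-methylidene-6H-1,3-dioxin-4-yl)oxy]trimethylsilane
Conditions: LiN(iPr)2, THF, −78 °C; Me3SiCl
Reagents that add atoms: chlorotrimethylsilane C[Si](C)(C)Cl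
Why: γ-Deprotonation of the dioxinone and O-silylation give the cross-conjugated silyl dienolate, the usual γ-nucleophilic acetoacetate equivalent.

Step 5
Reactants: 6 (E)-4-(benzyloxy)-3-methylbut-2-enal; 8 silyl dienolate
Product: 10 6-[(2R,3E)-5-(benzyloxy)-2-hydroxy-4-methylpent-3-enyl]-2,2-dimethyl-4H-1,3-dioxin-4-one, via trimethylsilyl ether 9 (not isolated)
Conditions: Cu(OTf)2 (2 mol %), (S)-Tol-BINAP (2.2 mol %), Bu4N[Ph3SiF2] (4 mol %), THF, −78 °C; then 1 M HCl, THF
Reagents that add atoms: none
Why: In this catalytic enantioselective vinylogous Mukaiyama aldol addition the bisphosphine copper dienolate attacks one face of the enal through its γ-carbon only, which forms C1–C2 and sets C2 as (R).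

Step 6
Reactants: 10 (R)-hydroxy dioxinone
Product: 12 (6R)-6-[(E)-3-(benzyloxy)-2-methylprop-1-enyl]oxane-2,4-dione, via acylketene 11 (not isolated)
Conditions: toluene (dilute), 110 °C
Reagents that add atoms: none
Why: Thermal retro-[4+2] loss of acetone unmasks an acylketene that the δ-hydroxyl captures intramolecularly, a standard dioxinone to β-keto-δ-lactone conversion that leaves C2 untouched.

Step 7
Reactants: 12 β-keto-δ-lactone
Product: 13 (2R)-2-[(E)-3-(benzyloxy)-2-methylprop-1-enyl]-6-oxo-3,6-dihydro-2H-pyran-4-yl trifluoromethanesulfonate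
Conditions: Tf2O, Et3N, CH2Cl2, −78 °C
Reagents that add atoms: trifluoromethanesulfonic anhydride O=S(=O)(C(F)(F)F)OS(=O)(=O)C(F)(F)F
Why: O-Sulfonylation of the enolised β-keto lactone between its two carbonyl groups gives the conjugated enol triflate and activates C10 for substitution.

Step 8
Reactants: 13 enol triflate
Product: 14 (6R)-4-allyl-6-[(E)-3-(benzyloxy)-2-methylprop-1-enyl]-5,6-dihydro-2H-pyran-2-one
Conditions: allylMgBr (2 equiv), CuI (1 equiv), THF, −78 °C; then 13, −78 °C; aq. NH4Cl
Reagents that add atoms: allylmagnesium bromide C=CC[Mg]Br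
Why: Allyl cuprates replace the triflate of alkenyl triflates at −78 °C, here by conjugate addition–elimination, which avoids zerovalent palladium and therefore ionisation of the allylic lactone C2–O bond.

Step 9
Reactants: 14 4-allyl unsaturated lactone
Product: 16 (4R,6R)-4-allyl-6-[(E)-3-(benzyloxy)-2-methylprop-1-enyl]-4-methyloxan-2-one, via trimethylsilyl ketene acetal 15 (not isolated)
Conditions: MeLi (2 equiv per Cu), CuI, Et2O, 0 °C; Me3SiCl, 14, −78 → −40 °C; aq. NH4Cl, then dilute HCl
Reagents that add atoms: methyllithium [Li]C; chlorotrimethylsilane C[Si](C)(C)Cl (silyl group of 15 only)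
Why: Me3SiCl-accelerated conjugate addition of lithium dimethylcuprate to a 6-substituted 5,6-dihydropyran-2-one occurs axially on the face anti to the pseudo-equatorial alkenyl group, so CH3 should enter trans and leave the allyl group cis (C10 set from C2), whereas allylic displacement would require attack at a fully substituted alkene terminus or a higher temperature.

Step 10
Reactants: 16 cis-(4R,6R)-δ-lactone
Product: 19 (1S,2R,6R)-6-allyl-2-[(benzyloxy)methyl]-2,6-dimethylcyclohex-3-ene-1-carboxylic acid, via silyl ketene acetal 17 (not isolated), via silyl ester 18 (not isolated)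
Conditions: LiN(iPr)2, THF–DMPU, −78 °C; tBuMe2SiCl, −78 °C → rt; solvent change to toluene, 110 °C; then 1 M HCl, THF, rt
Reagents that add atoms: tert-butyldimethylsilyl chloride CC(C)(C)[Si](C)(C)Cl (silyl group of 17 and 18 only)
Why: The amide base removes a C5 hydrogen (the only α-position) and the silyl chloride traps the enolate on oxygen as 17, whose C5=C6 geometry is fixed by the ring; on heating, O–C2 breaks and C4–C5 forms in one concerted suprafacial [3,3] shift, the Ireland–Claisen rearrangement of a lactone silyl ketene acetal, a known carbocycle synthesis. Ring A (C5–C4–C3–C2–C1–C10) closes by this sigmatropic C–C bond formation: O and C6 leave the old ring while C3 and C4 enter the new one, so a six-membered lactone becomes a six-membered carbocycle and C6 ends as the exocyclic carboxyl on C5. Because C5 and C2 are tied by the two-atom C10–C1 bridge, the alkenyl group has to swing over the ketene acetal, and only a boat-shaped array is within reach. C5 is therefore set by C2, since C4 bonds to the ring face that carried the alkenyl group (cis to allyl, trans to the C10 methyl), which places C6 cis to that methyl as a trans-fused decalin requires; C4 is set by the (E)-geometry read through the boat, which puts CH2OBn cis to C6 and the C4 methyl cis to H5. The step needs this pathway to outrun C-silylation and the Cope shift open to the C6=C5–C10–C9–C8=C7 diene; the bulky silyl chloride in a dipolar cosolvent favours O-silylation, and the silyloxy donor on C6 holds the Claisen barrier well below that of an all-carbon Cope process.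

Step 11
Reactants: 19 ring A carboxylic acid
Product: 20 [(1S,2R,6R)-6-allyl-2-[(benzyloxy)methyl]-2,6-dimethylcyclohex-3-en-1-yl]methanol
Conditions: LiAlH4, THF, 0 °C → reflux; aq. NaOH work-up
Reagents that add atoms: none
Why: Hydride reduction with hot LiAlH4 should cope with the doubly neopentyl carboxyl and touches neither the alkenes nor the benzyl ether.

Step 12
Reactants: 20 ring A primary alcohol
Product: 21 (1S,2R,6R)-6-allyl-2-[(benzyloxy)methyl]-2,6-dimethylcyclohex-3-ene-1-carbaldehyde
Conditions: Dess–Martin periodinane, CH2Cl2, 0 °C → rt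
Reagents that add atoms: none
Why: Dess–Martin oxidation stops at the aldehyde under nearly neutral conditions, so the C5 centre next to the new carbonyl is not put at risk.

Step 13
Reactants: 21 ring A aldehyde
Product: 22 (1S,2R,6S)-2-[(benzyloxy)methyl]-2,6-dimethyl-6-(2-oxopropyl)cyclohex-3-ene-1-carbaldehyde
Conditions: PdCl2 (10 mol %), CuCl, O2 (1 atm), DMF–H2O, rt
Reagents that add atoms: water O
Why: Wacker–Tsuji oxidation is selective for the monosubstituted alkene with Markovnikov delivery of oxygen to C8, and the hindered cis-disubstituted C2=C3 bond stays inert.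

Step 14
Reactants: 22 keto aldehyde
Product: 24 (4aS,5R,8aS)-5-[(benzyloxy)methyl]-5,8a-dimethyl-4a,5,8,8a-tetrahydronaphthalen-2(1H)-one, via ketol 23 (not isolated)
Conditions: KOH (cat.), MeOH, 0 °C → rt
Reagents that add atoms: none
Why: In this intramolecular aldol condensation only the C7 enolate can reach C6 through a six-membered ring (C9 or C5 would give four-membered rings), and the trans-diequatorial formyl and acetonyl groups should close trans-fused ring B faster than the C5–H, shielded by two quaternary neighbours, is exchanged.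

Step 15
Reactants: 25 (E)-4,4-dimethoxybut-2-enal
Product: 26 (E)-4,4-dimethoxybut-2-en-1-ol
Conditions: NaBH4, MeOH, 0 °C
Reagents that add atoms: none
Why: Borohydride 1,2-reduction of the enal leaves the acetal and the alkene intact.

Step 16
Reactants: 26 (E)-4,4-dimethoxybut-2-en-1-ol
Product: 27 (E)-4-bromo-1,1-dimethoxybut-2-ene
Conditions: CBr4, PPh3, CH2Cl2, −20 → 0 °C
Reagents that add atoms: carbon tetrabromide BrC(Br)(Br)Br
Why: The Appel reaction converts the primary allylic alcohol into the bromide under essentially neutral conditions that the acetal survives.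

Step 17
Reactants: 24 bicyclic enone; 27 (E)-4-bromo-1,1-dimethoxybut-2-ene
Product: 28 (1R,4aS,5R,8aR)-5-[(benzyloxy)methyl]-1-[(E)-4,4-dimethoxybut-2-enyl]-5,8a-dimethyl-4a,5,8,8a-tetrahydronaphthalen-2(1H)-one
Conditions: LiN(iPr)2, THF, −78 °C; DMPU, 27, −78 → −20 °C
Reagents that add atoms: none
Why: Kinetic deprotonation of a cyclohexenone occurs at the α′-carbon, here C9, which removes the C7/C9 regiochemical problem of the saturated ketone, and the cross-conjugated dienolate should be alkylated by the reactive allylic bromide anti to the angular C10 methyl, so the C9 epimer of the target series is expected and is corrected in step 18.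

Step 18
Reactants: 28 C9-alkylated enone
Product: 30 (1S,4aS,5R,8aR)-1-(4,4-dimethoxybutyl)-5-(hydroxymethyl)-5,8a-dimethyloctahydronaphthalen-2(1H)-one, via 9-epi ketone 29 (not isolated)
Conditions: H2 (3 atm), 10% Pd/C, MeOH, rt; filter; NaOMe (cat.), MeOH, rt
Reagents that add atoms: none
Why: Heterogeneous hydrogenation saturates C2=C3, C6=C7 and C12=C13 and cleaves the benzyl ether in one operation without creating a stereocentre, and methoxide then equilibrates the enolisable C9 to the equatorial side chain (H9 axial and anti to the C10 methyl) that is the stable arrangement of labdan-8-ones.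

Step 19
Reactants: 30 C8 ketone
Product: 31 [(1R,4aS,5R,8aS)-5-(4,4-dimethoxybutyl)-1,4a-dimethyl-6-methylidenedecahydronaphthalen-1-yl]methanol
Conditions: Ph3PCH3Br, KOtBu (excess), THF, rt → 60 °C
Reagents that add atoms: methyltriphenylphosphonium bromide C[P+](c1ccccc1)(c1ccccc1)c1ccccc1.[Br-]
Why: Wittig methylenation with excess ylide is the standard way from 8-oxolabdanes to the 8(17)-alkene; the C19 alkoxide is a spectator and C9 already holds its stable configuration.

Step 20
Reactants: 31 exocyclic alkene acetal; 32 glyoxylic acid (monohydrate)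
Product: 34 5-hydroxy-4-{2-[(1R,4aS,5R,8aS)-5-(hydroxymethyl)-5,8a-dimethyl-2-methylidenedecahydronaphthalen-1-yl]ethyl}furan-2(5H)-one (both C16 epimers), via aldehyde 33 (not isolated)
Conditions: morpholine·HCl, 1,4-dioxane–H2O, rt → 90 °C
Reagents that add atoms: water O
Why: The aqueous acid frees the C16 aldehyde, its morpholine enamine condenses at C13 with glyoxylic acid in an aldol condensation, and the resulting (Z)-formylacrylic acid closes to the 4-substituted 5-hydroxybutenolide, a known annulation of aldehydes that bear an α-CH2 group.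

Step 21
Reactants: 34 γ-hydroxybutenolide
Product: 36 4-{2-[(1R,4aS,5R,8aS)-5-(hydroxymethyl)-5,8a-dimethyl-2-methylidenedecahydronaphthalen-1-yl]ethyl}furan-2(5H)-one, via hydroxy acid 35 (not isolated)
Conditions: NaBH4, MeOH, 0 °C; then 1 M HCl to pH 2
Reagents that add atoms: none
Why: Borohydride reduces the open aldehyde tautomer of the pseudo-acid to the (Z)-γ-hydroxy acid, which lactonises on acidification, the usual conversion of γ-hydroxybutenolides into butenolides.

Step 22
Reactants: 36 19-hydroxy butenolide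
Product: 37 [(1R,4aS,5R,8aS)-1,4a-dimethyl-6-methylidene-5-[2-(5-oxo-2,5-dihydrofuran-3-yl)ethyl]decahydronaphthalen-1-yl]methyl acetate (CNP0189477.2)
Conditions: Ac2O, pyridine, DMAP (cat.), CH2Cl2, rt
Reagents that add atoms: acetic anhydride CC(=O)OC(C)=O
Why: DMAP-catalysed acylation of the axial neopentyl C19 alcohol, the only hydroxyl left, completes the target.

**Compound list**
1 | prop-2-yn-1-ol | C#CCO | starting material
2 | (E)-3-(dimethylalumanyl)-2-methylprop-2-enyl dimethylaluminium alkoxide | C[Al](C)/C=C(\C)CO[Al](C)C | intermediate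
3 | (E)-3-iodo-2-methylprop-2-en-1-ol | OC/C(C)=C/I | intermediate
4 | {[(E)-3-iodo-2-methylprop-2-enyl]oxymethyl}benzene | I/C=C(\C)COCc1ccccc1 | intermediate
5 | [(E)-3-(benzyloxy)-2-methylprop-1-enyl]lithium | [Li]/C=C(\C)COCc1ccccc1 | intermediate
6 | (E)-4-(benzyloxy)-3-methylbut-2-enal | O=C/C=C(\C)COCc1ccccc1 | intermediate
7 | 2,2,6-trimethyl-4H-1,3-dioxin-4-one | CC1=CC(=O)OC(C)(C)O1 | starting material
8 | [(2,2-dimethyl-6-methylidene-6H-1,3-dioxin-4-yl)oxy]trimethylsilane | C=C1C=C(O[Si](C)(C)C)OC(C)(C)O1 | intermediate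
9 | trimethylsilyl ether of 10 (2R) | CC1(C)OC(=O)C=C(C[C@@H](O[Si](C)(C)C)/C=C(\C)COCc2ccccc2)O1 | intermediate
10 | 6-[(2R,3E)-5-(benzyloxy)-2-hydroxy-4-methylpent-3-enyl]-2,2-dimethyl-4H-1,3-dioxin-4-one | CC1(C)OC(=O)C=C(C[C@@H](O)/C=C(\C)COCc2ccccc2)O1 | intermediate
11 | (5R,6E)-8-(benzyloxy)-5-hydroxy-7-methyl-3-oxoocta-1,6-dien-1-one (acylketene) | O=C=CC(=O)C[C@@H](O)/C=C(\C)COCc1ccccc1 | intermediate
12 | (6R)-6-[(E)-3-(benzyloxy)-2-methylprop-1-enyl]oxane-2,4-dione | O=C1CC(=O)C[C@@H](O1)/C=C(\C)COCc2ccccc2 | intermediate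
13 | (2R)-2-[(E)-3-(benzyloxy)-2-methylprop-1-enyl]-6-oxo-3,6-dihydro-2H-pyran-4-yl trifluoromethanesulfonate | O=C1C=C(OS(=O)(=O)C(F)(F)F)C[C@@H](O1)/C=C(\C)COCc2ccccc2 | intermediate
14 | (6R)-4-allyl-6-[(E)-3-(benzyloxy)-2-methylprop-1-enyl]-5,6-dihydro-2H-pyran-2-one | O=C1C=C(CC=C)C[C@@H](O1)/C=C(\C)COCc2ccccc2 | intermediate
15 | {[(2R,4R)-4-allyl-2-[(E)-3-(benzyloxy)-2-methylprop-1-enyl]-4-methyl-3,4-dihydro-2H-pyran-6-yl]oxy}trimethylsilane | C[Si](C)(C)OC1=C[C@](C)(CC=C)C[C@@H](O1)/C=C(\C)COCc2ccccc2 | intermediate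
16 | (4R,6R)-4-allyl-6-[(E)-3-(benzyloxy)-2-methylprop-1-enyl]-4-methyloxan-2-one (allyl cis to alkenyl) | O=C1C[C@](C)(CC=C)C[C@@H](O1)/C=C(\C)COCc2ccccc2 | intermediate
17 | {[(2R,4R)-4-allyl-2-[(E)-3-(benzyloxy)-2-methylprop-1-enyl]-4-methyl-3,4-dihydro-2H-pyran-6-yl]oxy}(tert-butyl)dimethylsilane | CC(C)(C)[Si](C)(C)OC1=C[C@](C)(CC=C)C[C@@H](O1)/C=C(\C)COCc2ccccc2 | intermediate
18 | tert-butyldimethylsilyl ester of 19 | CC(C)(C)[Si](C)(C)OC(=O)[C@@H]1[C@](C)(COCc2ccccc2)C=CC[C@@]1(C)CC=C | intermediate
19 | (1S,2R,6R)-6-allyl-2-[(benzyloxy)methyl]-2,6-dimethylcyclohex-3-ene-1-carboxylic acid | OC(=O)[C@@H]1[C@](C)(COCc2ccccc2)C=CC[C@@]1(C)CC=C | intermediate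
20 | [(1S,2R,6R)-6-allyl-2-[(benzyloxy)methyl]-2,6-dimethylcyclohex-3-en-1-yl]methanol | OC[C@@H]1[C@](C)(COCc2ccccc2)C=CC[C@@]1(C)CC=C | intermediate
21 | (1S,2R,6R)-6-allyl-2-[(benzyloxy)methyl]-2,6-dimethylcyclohex-3-ene-1-carbaldehyde | O=C[C@@H]1[C@](C)(COCc2ccccc2)C=CC[C@@]1(C)CC=C | intermediate
22 | (1S,2R,6S)-2-[(benzyloxy)methyl]-2,6-dimethyl-6-(2-oxopropyl)cyclohex-3-ene-1-carbaldehyde | O=C[C@@H]1[C@](C)(COCc2ccccc2)C=CC[C@@]1(C)CC(C)=O | intermediate
23 | (4aS,5R,8aS)-5-[(benzyloxy)methyl]-4-hydroxy-5,8a-dimethyl-3,4,4a,5,8,8a-hexahydronaphthalen-2(1H)-one (carbinol epimers) | O=C1CC(O)[C@@H]2[C@](C)(COCc3ccccc3)C=CC[C@@]2(C)C1 | intermediate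
24 | (4aS,5R,8aS)-5-[(benzyloxy)methyl]-5,8a-dimethyl-4a,5,8,8a-tetrahydronaphthalen-2(1H)-one | O=C1C=C[C@@H]2[C@](C)(COCc3ccccc3)C=CC[C@@]2(C)C1 | intermediate
25 | (E)-4,4-dimethoxybut-2-enal | COC(OC)/C=C/C=O | starting material
26 | (E)-4,4-dimethoxybut-2-en-1-ol | COC(OC)/C=C/CO | intermediate
27 | (E)-4-bromo-1,1-dimethoxybut-2-ene | COC(OC)/C=C/CBr | intermediate
28 | (1R,4aS,5R,8aR)-5-[(benzyloxy)methyl]-1-[(E)-4,4-dimethoxybut-2-enyl]-5,8a-dimethyl-4a,5,8,8a-tetrahydronaphthalen-2(1H)-one | O=C1C=C[C@@H]2[C@](C)(COCc3ccccc3)C=CC[C@@]2(C)[C@H]1C/C=C/C(OC)OC | intermediate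
29 | (1R,4aS,5R,8aR)-1-(4,4-dimethoxybutyl)-5-(hydroxymethyl)-5,8a-dimethyloctahydronaphthalen-2(1H)-one | O=C1CC[C@@H]2[C@](C)(CO)CCC[C@@]2(C)[C@H]1CCCC(OC)OC | intermediate
30 | (1S,4aS,5R,8aR)-1-(4,4-dimethoxybutyl)-5-(hydroxymethyl)-5,8a-dimethyloctahydronaphthalen-2(1H)-one | O=C1CC[C@@H]2[C@](C)(CO)CCC[C@@]2(C)[C@@H]1CCCC(OC)OC | intermediate
31 | [(1R,4aS,5R,8aS)-5-(4,4-dimethoxybutyl)-1,4a-dimethyl-6-methylidenedecahydronaphthalen-1-yl]methanol | C=C1CC[C@@H]2[C@](C)(CO)CCC[C@@]2(C)[C@@H]1CCCC(OC)OC | intermediate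
32 | glyoxylic acid (used as the monohydrate) | O=CC(=O)O | starting material
33 | 4-[(1R,4aS,5R,8aS)-5-(hydroxymethyl)-5,8a-dimethyl-2-methylidenedecahydronaphthalen-1-yl]butanal | C=C1CC[C@@H]2[C@](C)(CO)CCC[C@@]2(C)[C@@H]1CCCC=O | intermediate
34 | 5-hydroxy-4-{2-[(1R,4aS,5R,8aS)-5-(hydroxymethyl)-5,8a-dimethyl-2-methylidenedecahydronaphthalen-1-yl]ethyl}furan-2(5H)-one (hemiacetal epimers) | C=C1CC[C@@H]2[C@](C)(CO)CCC[C@@]2(C)[C@@H]1CCC1=CC(=O)OC1O | intermediate
35 | (2Z)-3-(hydroxymethyl)-5-[(1R,4aS,5R,8aS)-5-(hydroxymethyl)-5,8a-dimethyl-2-methylidenedecahydronaphthalen-1-yl]pent-2-enoic acid | C=C1CC[C@@H]2[C@](C)(CO)CCC[C@@]2(C)[C@@H]1CC/C(CO)=C/C(=O)O | intermediate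
36 | 4-{2-[(1R,4aS,5R,8aS)-5-(hydroxymethyl)-5,8a-dimethyl-2-methylidenedecahydronaphthalen-1-yl]ethyl}furan-2(5H)-one | C=C1CC[C@@H]2[C@](C)(CO)CCC[C@@]2(C)[C@@H]1CCC1=CC(=O)OC1 | intermediate
37 | [(1R,4aS,5R,8aS)-1,4a-dimethyl-6-methylidene-5-[2-(5-oxo-2,5-dihydrofuran-3-yl)ethyl]decahydronaphthalen-1-yl]methyl acetate | C=C1CC[C@@H]2[C@](C)(COC(C)=O)CCC[C@@]2(C)[C@@H]1CCC1=CC(=O)OC1 | target

**Step count**
Total step count: 22. Longest linear sequence: 19 (steps 1–3, 5–14 and 17–22).

**Steps most likely to fail**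

Step 10.
- What may go wrong: sluggish enolisation or C-silylation at the neopentyl-type C5, or thermal decay of the ketene acetal before the congested C4–C5 bond can form.
- The fallback sets out from 16 and comes back at 21. It keeps the same [3,3] disconnection at the aldehyde oxidation level.
- iBu2AlH (toluene, −78 °C) reduces 16 to the lactol F1, and MsCl/Et3N (THF, 0 °C → reflux) eliminates it to the 3,4-dihydro-2H-pyran F2.
- This allyl vinyl ether needs neither base nor silylating agent and withstands long heating. At 180–200 °C (o-dichlorobenzene, sealed tube) the thermal Claisen rearrangement of a 2-alkenyl-dihydropyran should pass through the same bridged boat and deliver aldehyde 21 directly, so steps 11 and 12 fall away.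

Step 9.
- What may go wrong: displacement of the allylic lactone carboxylate by the cuprate, γ-deprotonation of the skipped diene, or erosion of facial selectivity.
- The fallback sets out from alkenyllithium 5 (made from 4 as in step 3) and comes back at 16. It builds C10 before any allylic C2–O bond exists and gives up the stereochemical relay in favour of a separation.
- Commercial diethyl (E)-3-methylpent-2-enedioate takes up an allyl group (allylMgBr, CuI, Me3SiCl, THF, −78 °C) to give diethyl 3-allyl-3-methylpentanedioate F3.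
- KOH in aqueous EtOH gives 3-allyl-3-methylpentanedioic acid F4, and Ac2O closes it to 4-allyl-4-methyloxane-2,6-dione F5.
- Alkenyllithium 5 opens the anhydride at −78 °C to the racemic keto acid F6.
- CBS reduction ((S)-Me-CBS oxazaborolidine, catecholborane, toluene, −78 °C) sets C2 as (R) and gives the hydroxy acid F7 as a pair of C10 epimers.
- Acid-catalysed lactonisation gives 16 together with the trans lactone F8, which is removed by chromatography.

Step 17.
- What may go wrong: failure of the SN2 attack at C9 next to the quaternary C10, proton transfer to the extended dienolate followed by attack at C7, or O-alkylation.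
- The fallback sets out from 24 and comes back at 30. It replaces alkylation by the sterically less demanding carbonyl addition.
- The same kinetic lithium dienolate adds to 4,4-dimethoxybutanal at −78 °C to give the β-hydroxy ketone F9.
- MsCl/Et3N followed by DBU dehydrates it to the C9=C11 alkylidene dienone F10.
- The hydrogenation and methoxide equilibration of step 18 then saturate all four C=C bonds, remove the benzyl group, settle C9, and give 30.

**Further compounds**
F1 | step 10 | (4R,6R)-4-allyl-6-[(E)-3-(benzyloxy)-2-methylprop-1-enyl]-4-methyloxan-2-ol (anomers) | OC1C[C@](C)(CC=C)C[C@@H](O1)/C=C(\C)COCc2ccccc2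
F2 | step 10 | (2R,4R)-4-allyl-2-[(E)-3-(benzyloxy)-2-methylprop-1-enyl]-4-methyl-3,4-dihydro-2H-pyran | C1=C[C@](C)(CC=C)C[C@@H](O1)/C=C(\C)COCc2ccccc2
F3 | step 9 | diethyl 3-allyl-3-methylpentanedioate | CCOC(=O)CC(C)(CC=C)CC(=O)OCC
F4 | step 9 | 3-allyl-3-methylpentanedioic acid | OC(=O)CC(C)(CC=C)CC(=O)O
F5 | step 9 | 4-allyl-4-methyloxane-2,6-dione | O=C1CC(C)(CC=C)CC(=O)O1
F6 | step 9 | (6E)-3-allyl-8-(benzyloxy)-3,7-dimethyl-5-oxooct-6-enoic acid (racemic) | OC(=O)CC(C)(CC=C)CC(=O)/C=C(\C)COCc1ccccc1
F7 | step 9 | (5R,6E)-3-allyl-8-(benzyloxy)-5-hydroxy-3,7-dimethyloct-6-enoic acid (both C3 epimers) | OC(=O)CC(C)(CC=C)C[C@@H](O)/C=C(\C)COCc1ccccc1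
F8 | step 9 | (4S,6R)-4-allyl-6-[(E)-3-(benzyloxy)-2-methylprop-1-enyl]-4-methyloxan-2-one | O=C1C[C@@](C)(CC=C)C[C@@H](O1)/C=C(\C)COCc2ccccc2
F9 | step 17 | (4aS,5R,8aR)-5-[(benzyloxy)methyl]-1-(1-hydroxy-4,4-dimethoxybutyl)-5,8a-dimethyl-4a,5,8,8a-tetrahydronaphthalen-2(1H)-one (C9 and C11 epimers) | O=C1C=C[C@@H]2[C@](C)(COCc3ccccc3)C=CC[C@@]2(C)C1C(O)CCC(OC)OC
F10 | step 17 | (4aS,5R,8aR)-5-[(benzyloxy)methyl]-1-(4,4-dimethoxybutylidene)-5,8a-dimethyl-4a,5,8,8a-tetrahydronaphthalen-2(1H)-one (alkylidene geometry immaterial) | O=C1C=C[C@@H]2[C@](C)(COCc3ccccc3)C=CC[C@@]2(C)C1=CCCC(OC)OC
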